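## Structural features

The target is a germacranolide: a ten-membered carbocycle (numbered C1–C10 here, with methyl carbon C14 on C10 and C15 on C4) fused across C6–C7 to a butenolide. The lactone oxygen is on C6, the C7=C11 double bond is tetrasubstituted, and C11 carries the lactone carbonyl C12 and the hydroxymethyl carbon C13. The carbocycle holds two trans-configured trisubstituted epoxides, C1–C10 and C4–C5, which stand 1,5 to each other, and C8 carries an (E)-2-methylbut-2-enoate (tiglate). There are six stereocentres, (1R,4R,5R,6S,8S,10R): C4, C5 and C6 are contiguous, the C6 and C8 oxygens flank sp2 C7 on the same face, and the epoxide oxygens sit as expected for attack on the outer faces of an (E,E)-cyclodeca-1,5-diene with both methyl groups on one side. The fragile parts are the epoxides (acid, transannular opening), the (E,E)-1,5-diene that precedes them (Cope rearrangement on heating), the γ-hydrogen of the butenolide at C6 (base), the allylic tiglate, and any β-oxygenated ketone on the way (elimination). The real difficulty is the medium ring with two trisubstituted alkenes of defined geometry next to the C6/C8 stereocentres, not any single functional group. The key step uses the 1,5-relationship of the C1–C10 and C4–C5 bonds: both can be the new bonds of one cyclobutane (C10–C1–C4–C5) made from a cyclohexenone (ring C5–C10, C6 carbonyl, C8 oxygen) and a cyclobutene (ring C1–C4, ester carbon C15 on C4). Breaking the other two cyclobutane bonds (C5–C10 and C1–C4) then opens the six- and four-membered rings into the ten-membered ring.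

## Logic of the disconnections

37 to 34. The four C–O bonds of the two epoxides are cut. The epoxides are the most fragile groups and so come last; the C1=C10 and C4=C5 alkenes of 34 are electron-rich, while C7=C11 and the alkene of the C8 ester are electron-poor. Four stereocentres are removed. The forward step must take its facial selectivity from the ring conformation, and both ring alkenes must already be E.

34 to 30, through 33 and 31, with 32 as the acyl donor. The C8–O acyl bond and the two O–Si bonds are cut. The unsaturated ester on C8 would not survive the enolate, hydride and strong-base steps, so it is attached after the butenolide is complete. This demands two silyl ethers of different lability in 30, the one on C8 being removed first while C13 stays protected.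

30 to 20 and 24, through 28 and 26. The C7=C11 bond (as a C7–C11 aldol bond plus loss of water) and the C12–O lactone bond are cut. The butenolide maps onto C7 of 20 and the ketone carbon of 24, which removes the lactone ring and the C6 stereocentre. The forward steps need enolisation at C7 only, reduction at C6 to the alcohol cis to C8–O, lactonisation at C6 (not C8), and elimination toward C7.

20 to 12, through 19, 18, 16, 15 and 13. No skeletal bond is cut: C15 is returned to the ester level and C6 is cycled through the alcohol. The ester on C4 is what the key step needs, and the lactone bridge of 15 between C15 and the C6 oxygen is the device that forces C3 trans to C6 at C4=C5. The price is a reduction and re-oxidation at C6 and a hydride displacement at C15 that must not transpose the alkene.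

12 to 11. The C5–C10 and C1–C4 bonds are re-formed. The ten-membered diene becomes the 6-4-4 ring system of 11, whose strain drives the forward fragmentation, so the medium-ring problem is exchanged for a small-ring cycloaddition. The forward step must cleave these two bonds and not C2–C3, must be faster than Cope rearrangement of the product, and fixes the C1=C10 geometry for good.

11 to 7 and 10. The C1–C10 and C4–C5 bonds are cut (the key step). What remains is two monocycles, of which 7 carries the only permanent stereocentre (C8). The forward step must be head-to-head (C4 to C5) and give the cis-anti-cis ring system.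

7 to 1, through 6, 5, 3 and 2. The C10–C14 bond is cut and the carbonyl is moved back by allylic transposition; the symmetry of the remaining carbinol carbons leads to 1, which is meso. The forward sequence needs one selection between enantiotopic groups (by an enzyme) and mild handling of a β-silyloxy enone.

10 to 8 through 9, and 24 to 21 through 22. One C=C is formed by loss of HBr in the first case, and one C=C is cleaved to the ketone in the second. Both are two-step preparations from purchased 8 and 21; 32 is purchased as well.

## Other disconnections considered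

Alternative 1: The cut is C2–C3, with C5–C10 re-formed, so that the ten-membered enol triflate A1 comes from the six-membered carbinol A2. In the forward sense KH/18-crown-6 would turn A2 into its alkoxide, a charge-accelerated [3,3] shift would expand the ring, and PhN(SO2CF3)2 would trap the enolate as A1. Three points speak for it. The chair transition state of a trans-dialkenyl carbinol dictates E geometry for both ring alkenes at low temperature, which is better than a thermolysis that leaves one geometry to a diradical. C15 is a methyl from the start, so the ester-to-methyl detour (steps 10–15 here) is not needed, again better. A later C7 ketone next to the C6 oxygen would allow a phosphonate butenolide annulation with no elimination problem. Against it, A2 needs four contiguous stereocentres, including the quaternary C10 and the tertiary carbinol C5 with the two alkenyl groups trans, on a ring already oxygenated at C6, C7 and C8. The C5 triflate of A1 must also still be reduced to C–H next to an allylic ether, and the protecting-group traffic is heavy. Both plans break C5–C10. This one makes one bond in a concerted anionic step, where the chosen plan makes two photochemically and breaks two thermally. On geometry control it is the better plan, on access to the ring-forming substrate the weaker, and the overall step count would probably be equal or higher.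

Alternative 2: The cut is the C6–O lactone bond. Pd(OAc)2 with a bis-sulfoxide ligand and benzoquinone would cleave a C6–H bond of the trienoic acid A4, and the carboxylate would close the butenolide A3. A3 has the same constitution and configuration as 30, so the endgame would be identical (an equal point). In its favour there is no ketone at C6, no reduction whose facial course must be controlled, and one step in place of the three used here (steps 18–20), which is better step economy at that stage. Against it, this is an endgame cut only and says nothing on how the ten-membered ring of A4 is made. The catalyst type is established for terminal alkenes, whereas here divalent palladium must select one doubly allylic CH2 among eight allylic positions. A π-allyl across C4–C6 could scramble the C4=C5 geometry or deliver oxygen to C4, and the (E,E)-1,5-diene may not tolerate the oxidant. C6 would be set relative to C8 by the macrocycle alone, as in step 19 here (equal), and the difficulty of the tetrasubstituted C7=C11 geometry moves into A4. Mechanistically it is C–H cleavage and inner-sphere C–O formation against carbonyl chemistry: shorter but less predictable.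

Alternative 3: The cut is C1–C2. 9-BBN would add to the terminal alkene of the open-chain diene A6, and Pd(dppf)Cl2 with base would couple the alkylborane with the C1 vinyl iodide to close the ring as A5. In its favour, both trisubstituted alkenes are made in open-chain precursors and the coupling retains geometry, so on alkene geometry this is the better plan. The tiglate is already in place, so only desilylation and epoxidation follow, also better. Against it, a ten-membered ring is the hardest size to close by cross-coupling, and nothing like strain release drives it (high dilution, dimers, β-hydride elimination of the alkylpalladium). The borane must add to the terminal position of a conjugated diene without forming allylboranes. Zerovalent palladium and aqueous base meet an allylic lactone C6–O bond, an allylic tiglate at C8 and the epimerisable C6–H. Finally, A6 needs C6 and C8 set in an acyclic butenolide, which is roughly as long as the route to 30. The chosen plan pays for the medium ring with the strain of two cyclobutanes and builds it before the sensitive groups exist; Alternative 3 has the cleaner stereochemical logic but the riskier ring closure.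

Key step: step 8

Remarks on the chemistry:

Assumption: the lipase acetylates the enantiotopic hydroxyl that leads to 3 as drawn; should the enzyme show the opposite preference, a lipase of complementary selectivity is chosen.

Configuration: C8 of 7 and 11 is S and corresponds to C8 (S) of 37. Compound 11 is head-to-head and cis-anti-cis, with the four-membered rings anti to the silyloxy group.

Remark on steps 8 and 9: the four stereocentres made in step 8 all become sp2 in step 9, so facial selectivity relative to C8 is not required. Only the regiochemistry and the cis-anti-cis relationship matter.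

Remark on alkene geometry: a cis-fused adduct opening through a chair cyclohexane-1,4-diyl cannot give both ring alkenes E. C1=C10 is expected E and C4=C5 with C3 cis to C6. Steps 10–11 therefore lock C4=C5 through a C15→O6 lactone before C15 is reduced.

Remark on lactonisation: the C6 and C8 hydroxyls are both γ to C12, so C8 stays silylated until the 12,6-lactone is closed.

## Route

Step 1
Reactants: 1 cis,cis-cyclohexane-1,3,5-triol
Product: 2 all-cis-5-[(tert-butyldimethylsilyl)oxy]cyclohexane-1,3-diol
Conditions: NaH (1.0 equiv), TBSCl (1.0 equiv), THF/DMF, 0 °C → rt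
Reagents that add atoms: tert-butyldimethylsilyl chloride, CC(C)(C)[Si](C)(C)Cl
Why: Statistical monosilylation of the mono-alkoxide; the product is meso, so no stereochemical question arises, and unreacted 1 is recovered.

Step 2
Reactants: 2 all-cis-5-[(tert-butyldimethylsilyl)oxy]cyclohexane-1,3-diol
Product: 3 (1R,3S,5S)-3-[(tert-butyldimethylsilyl)oxy]-5-hydroxycyclohexyl acetate
Conditions: Candida antarctica lipase B (immobilised), vinyl acetate, 30 °C
Reagents that add atoms: vinyl acetate, CC(=O)OC=C
Why: Enzymatic desymmetrisation by irreversible transesterification distinguishes the two enantiotopic hydroxyls of the meso diol; this sets the absolute configuration of the whole series, because the hydroxyl left free becomes the carbonyl carbon.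

Step 3
Reactants: 3 (1R,3S,5S)-3-[(tert-butyldimethylsilyl)oxy]-5-hydroxycyclohexyl acetate
Product: 5 (R)-5-[(tert-butyldimethylsilyl)oxy]cyclohex-2-en-1-one, via keto acetate 4 (not isolated)
Conditions: Dess–Martin periodinane, pyridine, CH2Cl2, 0 °C → rt; then Et3N, 0 °C
Reagents that add atoms: none
Why: Dess–Martin oxidation followed by E1cB loss of acetate, a far better leaving group than the silanolate on the other β-carbon; the silyloxy stereocentre is untouched.

Step 4
Reactants: 5 (R)-5-[(tert-butyldimethylsilyl)oxy]cyclohex-2-en-1-one
Product: 6 (5R)-5-[(tert-butyldimethylsilyl)oxy]-1-methylcyclohex-2-en-1-ol (both C1 epimers)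
Conditions: MeLi, Et2O, −78 °C; then H2O
Reagents that add atoms: methyllithium, [Li]C
Why: 1,2-Addition of the hard organolithium to the enone carbonyl at low temperature outruns enolisation and loss of silanolate; the new carbinol centre is a mixture that becomes sp2 in step 5.

Step 5
Reactants: 6 (5R)-5-[(tert-butyldimethylsilyl)oxy]-1-methylcyclohex-2-en-1-ol
Product: 7 (S)-5-[(tert-butyldimethylsilyl)oxy]-3-methylcyclohex-2-en-1-one
Conditions: IBX, DMSO, 55 °C
Reagents that add atoms: 2-iodoxybenzoic acid, O=C1OI(=O)(O)c2ccccc12
Why: Oxidative 1,3-transposition of a tertiary allylic alcohol (Babler–Dauben type, here through the pentavalent iodine ester): the oxygen is moved to the far allylic carbon and oxidised, which leaves the methyl on the β-carbon. The silyloxy carbon is not involved; it is C8 of the target and is now S.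

Step 6
Reactants: 8 ethyl 1-bromocyclobutane-1-carboxylate
Product: 9 cyclobut-1-ene-1-carboxylic acid
Conditions: KOH, PhMe, reflux; then aq. HCl
Reagents that add atoms: potassium hydroxide, [K+].[OH-]
Why: E2 dehydrobromination of the tertiary α-bromo ester with saponification in the same pot, the classical entry to the cyclobutene acid (the bromo ester is the α-bromination product of cyclobutanecarboxylic acid and is a catalogue compound).

Step 7
Reactants: 9 cyclobut-1-ene-1-carboxylic acid
Product: 10 methyl cyclobut-1-ene-1-carboxylate
Conditions: TMSCHN2, MeOH/PhMe, 0 °C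
Reagents that add atoms: (trimethylsilyl)diazomethane, C[Si](C)(C)C=[N+]=[N-]
Why: Methyl ester formation without base or heat, which the strained, polymerisable acrylate would not tolerate; 10 is used at once.

Step 8
Reactants: 7 (S)-5-[(tert-butyldimethylsilyl)oxy]-3-methylcyclohex-2-en-1-one; 10 methyl cyclobut-1-ene-1-carboxylate
Product: 11 methyl (8S)-8-[(tert-butyldimethylsilyl)oxy]-6-methyl-10-oxotricyclo[4.4.0.0(2,5)]decane-2-carboxylate (head-to-head cis-anti-cis adduct)
Conditions: hν (350 nm, Pyrex), 10 (5 equiv), CH2Cl2, −20 °C; then filtration through SiO2/Et3N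
Reagents that add atoms: none
Why: Excitation of 7 and intersystem crossing give the twisted triplet enone, which bonds through C10 to the unsubstituted alkene carbon C1 of 10; the resulting triplet 1,4-diradical (α-keto radical at C5, tertiary ester-stabilised radical at C4) closes the C4–C5 bond after spin inversion. The closest known reaction type is the intermolecular [2+2] photocycloaddition of cyclohexenones with electron-poor cyclobutene esters. The one ring closed is the central cyclobutane C10–C1–C4–C5, formed in an intermolecular, stepwise way (radical addition, then 1,4-diradical recombination). Head-to-head orientation is what the step needs; it is the normal course for an acceptor-substituted alkene, because the first bond leaves the radical on the ester-bearing carbon, which then joins the enone α-carbon. C1 and C4 are cis by constraint of the cyclobutene ring. C5 and C10 end cis-fused because that is the stable 6–4 fusion and C5 is epimerisable next to the ketone (the amine-treated silica converges any trans-fused adduct). The two four-membered rings are anti across the central ring because the CH2CH2 bridge of 10 approaches turned away from the cyclohexanone ring, and the less hindered enone face is the one opposite the C8 silyloxy group. Facial selectivity is convenient for analysis but not essential, since all four new centres become sp2 in step 9.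

Step 9
Reactants: 11 methyl (8S)-8-[(tert-butyldimethylsilyl)oxy]-6-methyl-10-oxotricyclo[4.4.0.0(2,5)]decane-2-carboxylate
Product: 12 methyl (8S)-8-[(tert-butyldimethylsilyl)oxy]-6-oxogermacra-1(10),4-dien-15-oate (C2 trans to C9; C3 cis to C6)
Conditions: PhMe (0.01 M), BHT, base-washed sealed tube, 150 °C
Reagents that add atoms: none
Why: Thermal cleavage of the bicyclo[2.2.0]hexane unit (the thermal half of a photo-thermal olefin metathesis): homolysis of the strained C1–C4 bond gives a cyclohexane-1,4-diyl with an ester-stabilised radical at C4, and scission of C5–C10 then releases both small rings as C1=C10 and C4=C5. Cleavage from the chair diyl that keeps C9 equatorial and turns C6 axial, away from the C4 ester, should give C1=C10 as the E alkene and C4=C5 with the ester trans to the C6 carbonyl; this second geometry is corrected in step 11. Conjugation of C4=C5 with both carbonyl groups holds the ten-membered ring against Cope contraction, and the temperature is kept at the lowest value that consumes 11.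

Step 10
Reactants: 12 methyl (8S)-8-[(tert-butyldimethylsilyl)oxy]-6-oxogermacra-1(10),4-dien-15-oate
Product: 13 methyl (8S)-8-[(tert-butyldimethylsilyl)oxy]-6-hydroxygermacra-1(10),4-dien-15-oate (both C6 epimers)
Conditions: NaBH4, CeCl3·7H2O, MeOH, −40 °C
Reagents that add atoms: none
Why: Luche 1,2-reduction of the enone carbonyl leaves the conjugated ester; both C6 epimers are carried on because C6 is re-oxidised in step 15, and the β-silyloxy ketone is removed before any basic step.

Step 11
Reactants: 13 methyl (8S)-8-[(tert-butyldimethylsilyl)oxy]-6-hydroxygermacra-1(10),4-dien-15-oate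
Product: 15 (8S)-8-[(tert-butyldimethylsilyl)oxy]germacra-1(10),4-dien-15,6-olide (C3 trans to C6), via phenylthio lactone 14 (not isolated)
Conditions: PhSH (0.2 equiv), DBU (0.2 equiv), PhMe, 50 °C
Reagents that add atoms: none
Why: Thiolate-catalysed isomerising lactonisation: reversible conjugate addition of PhS− at C5 frees rotation about C4–C5, the C6 hydroxyl closes onto the C15 ester, and E1cB loss of thiolate from 14 regenerates C4=C5 inside the five-membered lactone. That ring can only hold C15 and C6 cis, so C3 ends trans to C6 as the target requires, whatever geometry step 9 delivered; the isolated C1=C10 alkene does not react with a thiolate.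

Step 12
Reactants: 15 (8S)-8-[(tert-butyldimethylsilyl)oxy]germacra-1(10),4-dien-15,6-olide
Product: 16 (8S)-8-[(tert-butyldimethylsilyl)oxy]germacra-1(10),4-diene-6,15-diol (C3 trans to C6)
Conditions: i-Bu2AlH (4 equiv), CH2Cl2, −78 → 0 °C; aq. potassium sodium tartrate
Reagents that add atoms: none
Why: 1,2-Reduction of the unsaturated lactone through the lactol to the ene-1,4-diol; no conjugate reduction occurs with this reagent and the alkene geometry fixed in step 11 is kept.

Step 13
Reactants: 16 (8S)-8-[(tert-butyldimethylsilyl)oxy]germacra-1(10),4-diene-6,15-diol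
Product: 18 (8S)-8-[(tert-butyldimethylsilyl)oxy]-15-chlorogermacra-1(10),4-dien-6-ol, via allylic mesylate 17 (not isolated)
Conditions: MsCl, 2,4,6-collidine, LiCl, DMF, 0 °C
Reagents that add atoms: lithium chloride, [Li+].[Cl-]
Why: Selective sulfonylation of the primary allylic hydroxyl and SN2 displacement by chloride in the same pot; the hindered secondary C6 hydroxyl is left, and the weak, hindered base avoids closure to the cyclic ether.

Step 14
Reactants: 18 (8S)-8-[(tert-butyldimethylsilyl)oxy]-15-chlorogermacra-1(10),4-dien-6-ol
Product: 19 (8S)-8-[(tert-butyldimethylsilyl)oxy]germacra-1(10),4-dien-6-ol (C2 trans to C9; C3 trans to C6)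
Conditions: LiEt3BH (2.5 equiv), THF, −78 → 0 °C; then H2O
Reagents that add atoms: none
Why: Direct SN2 hydride displacement of the primary allylic chloride, with no allyl radical, anion or π-allyl intermediate, so the C4=C5 geometry is retained; the C6 alkoxide is held as its triethylborane ate complex and does not attack C15.

Step 15
Reactants: 19 (8S)-8-[(tert-butyldimethylsilyl)oxy]germacra-1(10),4-dien-6-ol
Product: 20 (8S)-8-[(tert-butyldimethylsilyl)oxy]germacra-1(10),4-dien-6-one (C2 trans to C9; C3 trans to C6)
Conditions: Dess–Martin periodinane, pyridine, CH2Cl2, 0 °C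
Reagents that add atoms: none
Why: Buffered Dess–Martin oxidation of the allylic alcohol to the enone without acid or base that could isomerise C4=C5 or cyclise the 1,5-diene.

Step 16
Reactants: 21 methyl 2-(hydroxymethyl)prop-2-enoate
Product: 22 methyl 2-({[tert-butyl(diphenyl)silyl]oxy}methyl)prop-2-enoate
Conditions: TBDPSCl, imidazole, CH2Cl2, rt
Reagents that add atoms: tert-butyldiphenylsilyl chloride, CC(C)(C)[Si](Cl)(c1ccccc1)c1ccccc1
Why: Standard silylation of a primary alcohol; this silyl group is chosen because it outlasts the C8 silyl ether under buffered HF (step 21).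

Step 17
Reactants: 22 methyl 2-({[tert-butyl(diphenyl)silyl]oxy}methyl)prop-2-enoate
Product: 24 methyl 3-{[tert-butyl(diphenyl)silyl]oxy}-2-oxopropanoate, via ozonide 23 (not isolated)
Conditions: O3, CH2Cl2, −78 °C; then Me2S, −78 °C → rt
Reagents that add atoms: ozone, [O-][O+]=O
Why: Ozonolysis of the 1,1-disubstituted alkene and reductive cleavage of the ozonide give the protected hydroxypyruvate; the silyl ether is inert to ozone, and 24 is kept anhydrous and used directly.

Step 18
Reactants: 20 (8S)-8-[(tert-butyldimethylsilyl)oxy]germacra-1(10),4-dien-6-one; 24 methyl 3-{[tert-butyl(diphenyl)silyl]oxy}-2-oxopropanoate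
Product: 26 methyl 2-[(8S)-8-[(tert-butyldimethylsilyl)oxy]-6-oxogermacra-1(10),4-dien-7-yl]-3-{[tert-butyl(diphenyl)silyl]oxy}-2-hydroxypropanoate (C7 and C11 epimers), via lithium enolate 25 (not isolated)
Conditions: LiN(i-Pr)2, THF, −78 °C; then 24, −78 °C; AcOH quench at −78 °C
Reagents that add atoms: none
Why: Kinetic deprotonation at the only α-CH2 (C7) gives the cross-conjugated lithium enolate, which adds to the very electrophilic ketone carbonyl of the α-keto ester (aldol addition), preferably on the face away from the C8 silyloxy group. The C7 and C11 centres both become sp2 in step 20, and the cold acidic quench prevents retro-aldol and loss of silanolate from C8.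

Step 19
Reactants: 26 aldol adduct (C7 and C11 epimers)
Product: 28 8-[(tert-butyldimethylsilyl)oxy]-13-{[tert-butyl(diphenyl)silyl]oxy}-11-hydroxygermacra-1(10),4-dien-12,6-olide (C6–O cis to C8–O; C7 and C11 epimers), via triol ester 27 (not isolated)
Conditions: NaBH4, CeCl3·7H2O, MeOH, −78 °C; then PPTS (cat.), PhMe, 40 °C
Reagents that add atoms: none
Why: Luche 1,2-reduction of the enone, then lactonisation of the C6 hydroxyl onto the C12 ester; C8–O is still silylated, so only the 12,6-lactone can form. Hydride is expected to add from the ring periphery to the conformer that keeps the C7 side chain and the C8 silyloxy group pseudo-equatorial. This places the new C6 oxygen pseudo-equatorial, trans to the C7 substituent and cis to C8–O as in the target, the medium-ring counterpart of equatorial-alcohol formation from a 2-substituted cyclohexanone.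

Step 20
Reactants: 28 hydroxy lactone (C7 and C11 epimers)
Product: 30 (6R,8S)-8-[(tert-butyldimethylsilyl)oxy]-13-{[tert-butyl(diphenyl)silyl]oxy}germacra-1(10),4,7(11)-trien-12,6-olide, via chlorosulfite 29 (not isolated)
Conditions: SOCl2, pyridine, CH2Cl2, −20 → 0 °C
Reagents that add atoms: none
Why: Dehydration of the tertiary α-hydroxy lactone through its chlorosulfite (E2 with pyridine): loss of the ring hydrogen on C7 gives the tetrasubstituted alkene conjugated with the lactone carbonyl, whereas the C13 hydrogens sit on an oxygen-bearing carbon and are removed less readily. C7 and C11 become sp2, so the C7 and C11 epimers of steps 18 and 19 converge on one compound.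

Step 21
Reactants: 30 (6R,8S)-8-[(tert-butyldimethylsilyl)oxy]-13-{[tert-butyl(diphenyl)silyl]oxy}germacra-1(10),4,7(11)-trien-12,6-olide
Product: 31 (6R,8S)-13-{[tert-butyl(diphenyl)silyl]oxy}-8-hydroxygermacra-1(10),4,7(11)-trien-12,6-olide
Conditions: HF·pyridine, pyridine, THF, 0 °C → rt
Reagents that add atoms: none
Why: Under buffered HF the secondary tert-butyldimethylsilyl ether is cleaved much faster than the primary tert-butyldiphenylsilyl ether; the medium is too weakly acidic to cyclise the diene and not basic enough to epimerise C6.

Step 22
Reactants: 31 (6R,8S)-13-{[tert-butyl(diphenyl)silyl]oxy}-8-hydroxygermacra-1(10),4,7(11)-trien-12,6-olide; 32 (E)-2-methylbut-2-enoyl chloride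
Product: 33 (6R,8S)-13-{[tert-butyl(diphenyl)silyl]oxy}-8-[(E)-2-methylbut-2-enoyloxy]germacra-1(10),4,7(11)-trien-12,6-olide
Conditions: 32, pyridine, DMAP (cat.), CH2Cl2, 0 °C → rt
Reagents that add atoms: none
Why: Nucleophile-catalysed acylation at oxygen, so C8 keeps its configuration; pyridine in place of a trialkylamine avoids vinylketene formation from the acid chloride and so keeps the E, conjugated ester.

Step 23
Reactants: 33 (6R,8S)-13-{[tert-butyl(diphenyl)silyl]oxy}-8-[(E)-2-methylbut-2-enoyloxy]germacra-1(10),4,7(11)-trien-12,6-olide
Product: 34 (6R,8S)-13-hydroxy-8-[(E)-2-methylbut-2-enoyloxy]germacra-1(10),4,7(11)-trien-12,6-olide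
Conditions: Bu4NF, AcOH (1:1), THF, 0 °C → rt
Reagents that add atoms: none
Why: Fluoride desilylation buffered with acetic acid, so that neither the tiglate, the lactone nor the C6 hydrogen meets free alkoxide or fluoride base; it is done before epoxidation so that the epoxides never see fluoride or acid.

Step 24
Reactants: 34 (6R,8S)-13-hydroxy-8-[(E)-2-methylbut-2-enoyloxy]germacra-1(10),4,7(11)-trien-12,6-olide
Product: 37 (1R,4R,5R,6S,8S,10R)-1,10:4,5-diepoxy-13-hydroxy-8-[(E)-2-methylbut-2-enoyloxy]germacr-7(11)-en-12,6-olide, via 1,10-monoepoxide 35 (not isolated), via 4,5-monoepoxide 36 (not isolated)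
Conditions: dimethyldioxirane (2.5 equiv), acetone, −20 → 0 °C
Reagents that add atoms: dimethyldioxirane, CC1(C)OO1
Why: Electrophilic epoxidation of the two electron-rich trisubstituted ring alkenes; the butenolide and tiglate alkenes are electron-poor and stay, and the neutral reagent leaves only acetone, so no acid is present to open the epoxides transannularly. Attack on the outer face of each alkene in the crown conformer (both methyl groups on one side, C6–O pseudo-equatorial) gives the 1,10- and 4,5-epoxides with the (1R,10R) and (4R,5R) configurations, the usual facial course for germacra-1(10),4-dienolides with this C6 configuration.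

## Compound list

1 | cis,cis-cyclohexane-1,3,5-triol (all-cis, meso) | O[C@H]1C[C@@H](O)C[C@@H](O)C1 | starting material
2 | all-cis-5-[(tert-butyldimethylsilyl)oxy]cyclohexane-1,3-diol (meso) | CC(C)(C)[Si](C)(C)O[C@H]1C[C@@H](O)C[C@@H](O)C1 | intermediate
3 | (1R,3S,5S)-3-[(tert-butyldimethylsilyl)oxy]-5-hydroxycyclohexyl acetate (all-cis) | CC(C)(C)[Si](C)(C)O[C@H]1C[C@@H](O)C[C@@H](OC(C)=O)C1 | intermediate
4 | (1S,3R)-3-[(tert-butyldimethylsilyl)oxy]-5-oxocyclohexyl acetate (cis; not isolated) | CC(C)(C)[Si](C)(C)O[C@H]1CC(=O)C[C@@H](OC(C)=O)C1 | intermediate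
5 | (R)-5-[(tert-butyldimethylsilyl)oxy]cyclohex-2-en-1-one | CC(C)(C)[Si](C)(C)O[C@H]1CC(=O)C=CC1 | intermediate
6 | (5R)-5-[(tert-butyldimethylsilyl)oxy]-1-methylcyclohex-2-en-1-ol (both C1 epimers) | CC(C)(C)[Si](C)(C)O[C@H]1CC(C)(O)C=CC1 | intermediate
7 | (S)-5-[(tert-butyldimethylsilyl)oxy]-3-methylcyclohex-2-en-1-one (ring = C5–C10 of the target, silyloxy carbon = C8) | CC(C)(C)[Si](C)(C)O[C@H]1CC(C)=CC(=O)C1 | intermediate
8 | ethyl 1-bromocyclobutane-1-carboxylate | CCOC(=O)C1(Br)CCC1 | starting material
9 | cyclobut-1-ene-1-carboxylic acid | OC(=O)C1=CCC1 | intermediate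
10 | methyl cyclobut-1-ene-1-carboxylate (ring = C1–C4, ester carbon = C15) | COC(=O)C1=CCC1 | intermediate
11 | methyl (8S)-8-[(tert-butyldimethylsilyl)oxy]-6-methyl-10-oxotricyclo[4.4.0.0(2,5)]decane-2-carboxylate; head-to-head, cis-anti-cis, four-membered rings anti to the silyloxy group; central cyclobutane C10–C1–C4–C5, ester on C4, ketone at C6 | CC(C)(C)[Si](C)(C)O[C@H]1C[C@]2(C)[C@H]3CC[C@@]3(C(=O)OC)[C@@H]2C(=O)C1 | intermediate
12 | methyl (8S)-8-[(tert-butyldimethylsilyl)oxy]-6-oxogermacra-1(10),4-dien-15-oate; C2 trans to C9, C3 cis to C6 (ester trans to the C6 carbonyl) | CC(C)(C)[Si](C)(C)O[C@H]1C/C(C)=C/CC/C(C(=O)OC)=C\C(=O)C1 | intermediate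
13 | methyl (8S)-8-[(tert-butyldimethylsilyl)oxy]-6-hydroxygermacra-1(10),4-dien-15-oate; alkenes as in 12; both C6 epimers | CC(C)(C)[Si](C)(C)O[C@H]1C/C(C)=C/CC/C(C(=O)OC)=C\C(O)C1 | intermediate
14 | (8S)-8-[(tert-butyldimethylsilyl)oxy]-5-(phenylsulfanyl)germacr-1(10)-en-15,6-olide (diastereomer mixture; not isolated) | CC(C)(C)[Si](C)(C)O[C@H]1C/C(C)=C/CCC2C(Sc3ccccc3)C(OC2=O)C1 | intermediate
15 | (8S)-8-[(tert-butyldimethylsilyl)oxy]germacra-1(10),4-dien-15,6-olide; C2 trans to C9; C4=C5 inside the butenolide, so C3 trans to C6; both C6 epimers | CC(C)(C)[Si](C)(C)O[C@H]1C/C(C)=C/CCC2=CC(OC2=O)C1 | intermediate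
16 | (8S)-8-[(tert-butyldimethylsilyl)oxy]germacra-1(10),4-diene-6,15-diol; C2 trans to C9, C3 trans to C6; both C6 epimers | CC(C)(C)[Si](C)(C)O[C@H]1C/C(C)=C/CC/C(CO)=C/C(O)C1 | intermediate
17 | 15-methanesulfonate of 16 (not isolated) | CC(C)(C)[Si](C)(C)O[C@H]1C/C(C)=C/CC/C(COS(C)(=O)=O)=C/C(O)C1 | intermediate
18 | (8S)-8-[(tert-butyldimethylsilyl)oxy]-15-chlorogermacra-1(10),4-dien-6-ol; alkenes as in 16 | CC(C)(C)[Si](C)(C)O[C@H]1C/C(C)=C/CC/C(CCl)=C/C(O)C1 | intermediate
19 | (8S)-8-[(tert-butyldimethylsilyl)oxy]germacra-1(10),4-dien-6-ol; both ring alkenes E; both C6 epimers | CC(C)(C)[Si](C)(C)O[C@H]1C/C(C)=C/CC/C(C)=C/C(O)C1 | intermediate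
20 | (8S)-8-[(tert-butyldimethylsilyl)oxy]germacra-1(10),4-dien-6-one; both ring alkenes E | CC(C)(C)[Si](C)(C)O[C@H]1C/C(C)=C/CC/C(C)=C/C(=O)C1 | intermediate
21 | methyl 2-(hydroxymethyl)prop-2-enoate | C=C(CO)C(=O)OC | starting material
22 | methyl 2-({[tert-butyl(diphenyl)silyl]oxy}methyl)prop-2-enoate | C=C(CO[Si](c1ccccc1)(c1ccccc1)C(C)(C)C)C(=O)OC | intermediate
23 | methyl 3-({[tert-butyl(diphenyl)silyl]oxy}methyl)-1,2,4-trioxolane-3-carboxylate (ozonide; not isolated) | COC(=O)C1(CO[Si](c2ccccc2)(c2ccccc2)C(C)(C)C)OCOO1 | intermediate
24 | methyl 3-{[tert-butyl(diphenyl)silyl]oxy}-2-oxopropanoate (carbons C12, C11, C13) | COC(=O)C(=O)CO[Si](c1ccccc1)(c1ccccc1)C(C)(C)C | intermediate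
25 | lithium C6(O)=C7 enolate of 20 (not isolated) | CC(C)(C)[Si](C)(C)O[C@H]1C/C(C)=C/CC/C(C)=C/C(O[Li])=C1 | intermediate
26 | aldol adduct: 20 carrying C(OH)(CO2Me)(CH2OSi) on C7; C7 and C11 epimers | CC(C)(C)[Si](C)(C)O[C@H]1C/C(C)=C/CC/C(C)=C/C(=O)C1C(O)(CO[Si](c2ccccc2)(c2ccccc2)C(C)(C)C)C(=O)OC | intermediate
27 | C6 alcohol of 26, C6–O cis to C8–O (not isolated) | CC(C)(C)[Si](C)(C)O[C@H]1C/C(C)=C/CC/C(C)=C/[C@@H](O)C1C(O)(CO[Si](c2ccccc2)(c2ccccc2)C(C)(C)C)C(=O)OC | intermediate
28 | 8-[(tert-butyldimethylsilyl)oxy]-13-{[tert-butyl(diphenyl)silyl]oxy}-11-hydroxygermacra-1(10),4-dien-12,6-olide; C6 and C8 as in the target; C7 and C11 epimers | CC(C)(C)[Si](C)(C)O[C@H]1C/C(C)=C/CC/C(C)=C/[C@H]2OC(=O)C(O)(CO[Si](c3ccccc3)(c3ccccc3)C(C)(C)C)C21 | intermediate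
29 | 11-O-chlorosulfite of 28 (not isolated) | CC(C)(C)[Si](C)(C)O[C@H]1C/C(C)=C/CC/C(C)=C/[C@H]2OC(=O)C(OS(Cl)=O)(CO[Si](c3ccccc3)(c3ccccc3)C(C)(C)C)C21 | intermediate
30 | (6R,8S)-8-[(tert-butyldimethylsilyl)oxy]-13-{[tert-butyl(diphenyl)silyl]oxy}germacra-1(10),4,7(11)-trien-12,6-olide; ring alkenes E | CC(C)(C)[Si](C)(C)O[C@H]1C/C(C)=C/CC/C(C)=C/[C@H]2OC(=O)C(CO[Si](c3ccccc3)(c3ccccc3)C(C)(C)C)=C12 | intermediate
31 | (6R,8S)-13-{[tert-butyl(diphenyl)silyl]oxy}-8-hydroxygermacra-1(10),4,7(11)-trien-12,6-olide | O[C@H]1C/C(C)=C/CC/C(C)=C/[C@H]2OC(=O)C(CO[Si](c3ccccc3)(c3ccccc3)C(C)(C)C)=C12 | intermediate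
32 | (E)-2-methylbut-2-enoyl chloride (tigloyl chloride) | C/C=C(\C)C(Cl)=O | starting material
33 | (6R,8S)-13-{[tert-butyl(diphenyl)silyl]oxy}-8-[(E)-2-methylbut-2-enoyloxy]germacra-1(10),4,7(11)-trien-12,6-olide | C/C=C(\C)C(=O)O[C@H]1C/C(C)=C/CC/C(C)=C/[C@H]2OC(=O)C(CO[Si](c3ccccc3)(c3ccccc3)C(C)(C)C)=C12 | intermediate
34 | (6R,8S)-13-hydroxy-8-[(E)-2-methylbut-2-enoyloxy]germacra-1(10),4,7(11)-trien-12,6-olide; ring alkenes E | C/C=C(\C)C(=O)O[C@H]1C/C(C)=C/CC/C(C)=C/[C@H]2OC(=O)C(CO)=C12 | intermediate
35 | (1R,6R,8S,10R)-1,10-epoxy-13-hydroxy-8-[(E)-2-methylbut-2-enoyloxy]germacra-4,7(11)-dien-12,6-olide (not isolated) | C/C=C(\C)C(=O)O[C@H]1C[C@@]2(C)O[C@@H]2CC/C(C)=C/[C@H]2OC(=O)C(CO)=C12 | intermediate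
36 | (4R,5R,6S,8S)-4,5-epoxy-13-hydroxy-8-[(E)-2-methylbut-2-enoyloxy]germacra-1(10),7(11)-dien-12,6-olide (not isolated) | C/C=C(\C)C(=O)O[C@H]1C/C(C)=C/CC[C@@]2(C)O[C@@H]2[C@H]2OC(=O)C(CO)=C12 | intermediate
37 | (1R,4R,5R,6S,8S,10R)-1,10:4,5-diepoxy-13-hydroxy-8-[(E)-2-methylbut-2-enoyloxy]germacr-7(11)-en-12,6-olide (CNP0111480.1) | C/C=C(\C)C(=O)O[C@H]1C[C@@]2(C)O[C@@H]2CC[C@@]2(C)O[C@@H]2[C@H]2OC(=O)C(CO)=C12 | target

## Step count and risk

Total: 24 steps. Longest linear sequence: 20 steps (steps 1–5, 8–15 and 18–24). The least certain steps are step 8 (key step) and steps 9, 11, 19, 20 and 24.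

For step 8, the key step, the most likely failure is erosion of head-to-head regioselectivity at the hindered, fully substituted C10, together with consumption of the strained acrylate 10 by oligomerisation during the long irradiation that a β,β-disubstituted enone needs. Trans-fused or syn adducts matter less, since they converge or become irrelevant in step 9. The fallback sets out from 7 and from the acid 9 in place of 10, and comes back to the route at 11. Irradiation of 7 with an excess of 9 should give the head-to-head adduct acid F1 by the same cycloaddition. Hydrogen bonding of the carboxyl group to the enone carbonyl holds the carboxyl-bearing carbon over C5, the acid is less prone to oligomerise, and F1 is separated from neutral by-products by base extraction. Methylation of F1 with TMSCHN2 then gives 11.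

For step 9, the most likely failure is fragmentation through the other chair of the diyl (C9 axial), which delivers C1=C10 as the Z alkene, together with drift of the product by Cope rearrangement at the temperature needed. The C1=C10 geometry cannot be repaired by the lactone device of step 11. The fallback is a stereospecific alkene inversion that sets out from 11 and comes back to the route at 15. Thermolysis as in step 9 would in that case give the 1(10)Z dienone ester F2 with the ester cis to the ketone. Luche reduction of F2 gives the hydroxy ester F3 and this lactonises at once to the 1(10)Z butenolide F4 without any isomerisation. Dimethyldioxirane epoxidises only the isolated C1=C10 alkene of F4 and gives the cis-epoxide F5 as either face isomer. HClO4 (cat.) in THF/H2O opens F5 with inversion to the anti 1,10-diol F6 (opening at either carbon gives a threo diol that leads to the same alkene). Thiocarbonyldiimidazole (DMAP, PhMe, 80 °C) converts F6 into the cyclic thionocarbonate F7 and Corey–Winter syn-elimination of F7 with 1,3-dimethyl-2-phenyl-1,3,2-diazaphospholidine at 40 °C gives the E alkene, that is 15.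

For step 11, the most likely failure is that the thiolate does not add to the hindered α,β-disubstituted enoate, so that no isomerisation occurs, or that base causes a prototropic shift of the γ-hydroxy enoate to the saturated keto ester. The fallback sets out from 13, replaces nucleophilic catalysis by direct photoisomerisation, and comes back to the route at 15. Irradiation of 13 at 254 nm (quartz, MeCN, PPTS cat.) equilibrates the enoate geometry. The C3-trans-to-C6 hydroxy ester F8 is drained from the photoequilibrium by lactonisation to 15, and the isolated C1=C10 alkene does not absorb at this wavelength.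

For step 19, the most likely failure is hydride delivery to the other face of the C6 carbonyl, because the ten-membered enone may react from a conformer other than the one assumed; the result is the wrong relative configuration at C6. The fallback sets out from 26 and comes back to the route at 28. Reduction and lactonisation as in step 19 would then give the 6-epi hydroxy lactone F9 instead of 28. Saponification of F9 (LiOH, THF/H2O) gives the 6-epi seco acid F10 and Mitsunobu lactonisation of F10 (PPh3, DIAD, PhMe, 0 °C) closes the ring with inversion at the allylic C6 carbinol to give 28. The tertiary C11 hydroxyl is not activated under these conditions.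

For step 20, the most likely failure is loss of regiocontrol in the elimination: for the C11 epimer whose leaving group has no antiperiplanar C7–H, proton removal from C13 would lead to an exocyclic enol ether. The fallback sets out from 20 and comes back to the route at 30; in it the C7=C11 alkene arises by enolisation and not by elimination. The enolate of 20 (LiN(i-Pr)2, −78 °C) adds to ethyl glyoxylate to give the glyoxylate aldol adduct F11 as a mixture of epimers. Luche reduction and lactonisation of F11 as in step 19 give the 13-nor 11-hydroxy lactone F12 and Dess–Martin oxidation of F12 gives, after enolisation of the new C11 carbonyl toward C7, the 11-hydroxybutenolide F13 in which C7 is sp2 whatever the earlier stereochemistry. PhN(SO2CF3)2 and Et3N convert F13 into the enol triflate F14 and Stille coupling of F14 with Bu3SnCH2OH (Pd2(dba)3, AsPh3, CuI, NMP, 50 °C) gives the C13 primary alcohol F15 by installing the hydroxymethyl group. TBDPSCl and imidazole convert F15 into 30. Oxidative addition into the electron-poor vinyl triflate should be much faster than ionisation of the hindered allylic C6–O bond.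

For step 24, the most likely failure is poor facial selectivity at one of the two ring alkenes, if the 7(11)-butenolide and the C8 ester shift the ring away from the crown conformer; diastereomeric epoxides would result. The fallback sets out from 34, comes back to the route at 37 and makes no new compound. It replaces substrate control by reagent control: ketone-catalysed (Shi-type) epoxidation with the D-fructose-derived ketone and KHSO5 in buffered MeCN/dimethoxymethane at 0 °C, whose spiro transition state is expected to deliver the R,R sense to both E-trisubstituted alkenes.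

## Further compounds

F1 | step 8 | (8S)-8-[(tert-butyldimethylsilyl)oxy]-6-methyl-10-oxotricyclo[4.4.0.0(2,5)]decane-2-carboxylic acid (head-to-head, cis-anti-cis; acid of 11) | CC(C)(C)[Si](C)(C)O[C@H]1C[C@]2(C)[C@H]3CC[C@@]3(C(=O)O)[C@@H]2C(=O)C1
F2 | step 9 | methyl (8S)-8-[(tert-butyldimethylsilyl)oxy]-6-oxogermacra-1(10),4-dien-15-oate with C2 cis to C9 and C3 trans to C6 | CC(C)(C)[Si](C)(C)O[C@H]1C/C(C)=C\CC/C(C(=O)OC)=C/C(=O)C1
F3 | step 9 | C6 alcohol of F2 (both C6 epimers; not isolated) | CC(C)(C)[Si](C)(C)O[C@H]1C/C(C)=C\CC/C(C(=O)OC)=C/C(O)C1
F4 | step 9 | 1(10)Z isomer of 15 | CC(C)(C)[Si](C)(C)O[C@H]1C/C(C)=C\CCC2=CC(OC2=O)C1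
F5 | step 9 | cis-1,10-epoxide of F4 (one face drawn; the other behaves alike) | CC(C)(C)[Si](C)(C)O[C@H]1C[C@@]2(C)O[C@H]2CCC2=CC(OC2=O)C1
F6 | step 9 | anti-1,10-diol from F5 | CC(C)(C)[Si](C)(C)O[C@H]1C[C@](C)(O)[C@@H](O)CCC2=CC(OC2=O)C1
F7 | step 9 | cyclic 1,10-thionocarbonate of F6 | CC(C)(C)[Si](C)(C)O[C@H]1C[C@]2(C)OC(=S)O[C@H]2CCC2=CC(OC2=O)C1
F8 | step 11 | methyl (8S)-8-[(tert-butyldimethylsilyl)oxy]-6-hydroxygermacra-1(10),4-dien-15-oate with C3 trans to C6 (not isolated) | CC(C)(C)[Si](C)(C)O[C@H]1C/C(C)=C/CC/C(C(=O)OC)=C/C(O)C1
F9 | step 19 | C6 epimer of 28 | CC(C)(C)[Si](C)(C)O[C@H]1C/C(C)=C/CC/C(C)=C/[C@@H]2OC(=O)C(O)(CO[Si](c3ccccc3)(c3ccccc3)C(C)(C)C)C21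
F10 | step 19 | seco acid of F9 (6-epi hydroxy acid) | CC(C)(C)[Si](C)(C)O[C@H]1C/C(C)=C/CC/C(C)=C/[C@H](O)C1C(O)(CO[Si](c2ccccc2)(c2ccccc2)C(C)(C)C)C(=O)O
F11 | step 20 | ethyl 2-[(8S)-8-[(tert-butyldimethylsilyl)oxy]-6-oxogermacra-1(10),4-dien-7-yl]-2-hydroxyacetate (C7 and C11 epimers) | CC(C)(C)[Si](C)(C)O[C@H]1C/C(C)=C/CC/C(C)=C/C(=O)C1C(O)C(=O)OCC
F12 | step 20 | 8-[(tert-butyldimethylsilyl)oxy]-11-hydroxy-13-norgermacra-1(10),4-dien-12,6-olide (C7 and C11 epimers) | CC(C)(C)[Si](C)(C)O[C@H]1C/C(C)=C/CC/C(C)=C/[C@H]2OC(=O)C(O)C21
F13 | step 20 | 8-[(tert-butyldimethylsilyl)oxy]-11-hydroxy-13-norgermacra-1(10),4,7(11)-trien-12,6-olide (enol of the α-keto lactone) | CC(C)(C)[Si](C)(C)O[C@H]1C/C(C)=C/CC/C(C)=C/[C@H]2OC(=O)C(O)=C12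
F14 | step 20 | 11-O-trifluoromethanesulfonate of F13 | CC(C)(C)[Si](C)(C)O[C@H]1C/C(C)=C/CC/C(C)=C/[C@H]2OC(=O)C(OS(=O)(=O)C(F)(F)F)=C12
F15 | step 20 | (6R,8S)-8-[(tert-butyldimethylsilyl)oxy]-13-hydroxygermacra-1(10),4,7(11)-trien-12,6-olide | CC(C)(C)[Si](C)(C)O[C@H]1C/C(C)=C/CC/C(C)=C/[C@H]2OC(=O)C(CO)=C12
F0 | step 24 | none | none
A1 | alternative 1 | ten-membered (E,E)-dienyl triflate with C6 PMB ether, C7 dioxolane and C8 MOM ether | COCO[C@H]1C/C(C)=C/CC/C(C)=C(OS(=O)(=O)C(F)(F)F)/[C@@H](OCc2ccc(OC)cc2)C13OCCO3
A2 | alternative 1 | 1-isopropenyl-2-methyl-2-vinylcyclohexanol precursor (alkenyl groups trans; C6 PMB ether, C7 dioxolane, C8 MOM ether) | COCO[C@H]1C[C@@](C)(C=C)[C@](O)(C(C)=C)[C@@H](OCc2ccc(OC)cc2)C13OCCO3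
A3 | alternative 2 | (6R,8S)-8-[(tert-butyldimethylsilyl)oxy]-13-{[tert-butyl(diphenyl)silyl]oxy}germacra-1(10),4,7(11)-trien-12,6-olide | CC(C)(C)[Si](C)(C)O[C@H]1C/C(C)=C/CC/C(C)=C/[C@H]2OC(=O)C(CO[Si](c3ccccc3)(c3ccccc3)C(C)(C)C)=C12
A4 | alternative 2 | (8S)-8-[(tert-butyldimethylsilyl)oxy]-13-{[tert-butyl(diphenyl)silyl]oxy}germacra-1(10),4,7(11)-trien-12-oic acid (carboxyl cis to C6) | CC(C)(C)[Si](C)(C)O[C@H]1C/C(C)=C/CC/C(C)=C/C/C1=C(/CO[Si](c2ccccc2)(c2ccccc2)C(C)(C)C)C(=O)O
A5 | alternative 3 | (6R,8S)-13-[(tert-butyldimethylsilyl)oxy]-8-[(E)-2-methylbut-2-enoyloxy]germacra-1(10),4,7(11)-trien-12,6-olide | C/C=C(\C)C(=O)O[C@H]1C/C(C)=C/CC/C(C)=C/[C@H]2OC(=O)C(CO[Si](C)(C)C(C)(C)C)=C12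
A6 | alternative 3 | open-chain butenolide with C6 (E)-2-methylbuta-1,3-dienyl group and C8 tiglate carrying the (E)-3-iodo-2-methylallyl group (C1–C2 seco precursor) | C/C=C(\C)C(=O)O[C@@H](C/C(C)=C/I)C1=C(CO[Si](C)(C)C(C)(C)C)C(=O)O[C@@H]1/C=C(\C)C=C
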